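**Plan**
1. Cuts: (i) the C–CH3 bond at the ring-B carbinol (MeLi on a ring-B ketone); (ii) the ring-B bond from that carbon to the bridge-bearing CH (acyl-radical hydroacylation); (iii) the central CH2–CH2 bond of the bridge (B-alkyl Suzuki–Miyaura); (iv) ring A at O–CMe2 and at the quaternary C–CH(O) bond; (v) rings C/D back to (R)-carvone.
2. Forward: ring D by RCM on allylated carvone, ring C by one-carbon ring expansion; separately ring A (oxepane) from nerol and a C4 nitrile; union at the bridge; ring B (cyclohexane) closed third from last.
3. Stereochemistry: (R)-carvone fixes the C/D fusion (cis by equilibration); convex-face epoxidation and hydroboration set the ring-D carbinol and the ring-C CH; a (Z)-allylboration under chiral acid control sets the quaternary carbon and O–CH of ring A.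
4. In ring B the bridge CH is set in the chair of the ring closure (and is epimerisable next to the ketone); the carbinol is set by equatorial MeLi attack.
5. Enabling feature: the ring-B carbinol carbon lies, through two CH2 groups, the O–CH of ring A and the methyl-bearing quaternary carbon, five atoms from the bridge carbon next to that quaternary centre. Without its methyl it is an acyl radical held for 6-exo attack by the two equatorial oxepane bonds; the axial angular methyl then shields one face of the resulting ketone.

Key step: step 18

Remark: ring A is carried as its (S)-configured secondary alcohol and oxidised only in the last step; the tertiary hydroxyl groups are never protected, on the assumption that 9-BBN spares the hindered tertiary hydroxyl or is released from it on basic work-up.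

**Route**

Step 1
Reactants: 1 (R)-carvone
Product: 3 (5R,6S)-6-allylcarvone, via lithium dienolate 2 (not isolated)
Conditions: LiN(iPr)2, THF, −78 °C; allyl bromide, DMPU, −78 → −20 °C
Reagents that add atoms: allyl bromide C=CCBr
Why: Enolate alkylation: kinetic deprotonation gives the cross-conjugated α′-dienolate and allyl bromide should enter anti to the neighbouring isopropenyl group, so the trans isomer is expected to predominate, the new centre being epimerisable and corrected in step 2.

Step 2
Reactants: 3 (5R,6S)-6-allylcarvone
Product: 5 cis-fused dienone (3aR,7aR)-3,6-dimethyl-1,3a,4,7a-tetrahydro-7H-inden-7-one, via trans-fused dienone 4 (not isolated)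
Conditions: second-generation Grubbs catalyst [(H2IMes)(PCy3)Cl2Ru=CHPh] (2 mol%), CH2Cl2, 40 °C; then DBU (0.5 equiv), 40 °C
Reagents that add atoms: none
Why: Ring-closing metathesis joins the allyl and isopropenyl groups to the trisubstituted cyclopentene of ring D while the electron-poor enone alkene stays inert, and DBU then equilibrates the α′-centre through the dienolate to the cis fusion, expected to be the more stable one because a cyclopentene whose sp2 carbon sits on the junction cannot span a trans fusion to the cyclohexenone without strain.

Step 3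
Reactants: 5 cis-fused dienone
Product: 7 (3aR,8aS)-3,6-dimethyl-3a,4,8,8a-tetrahydroazulen-7(1H)-one, via C-silyl ketone 6 (not isolated)
Conditions: Me3SiCHN2, BF3·OEt2, CH2Cl2, −78 → −40 °C; then 1 M HCl, THF, rt
Reagents that add atoms: trimethylsilyldiazomethane C[Si](C)(C)C=[N+]=[N-]
Why: Lewis-acid-promoted diazoalkane homologation of a ketone (Tiffeneau–Demjanov-type ring expansion): the diazo carbon adds to the activated carbonyl and the sp3 ring-fusion carbon should migrate in preference to the vinylic carbon, with retention, so that CH2 is inserted on the saturated side and the cis fusion is kept, acid then removing the silyl group.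

Step 4
Reactants: 7 cycloheptenone
Product: 11 (3aR,8aR)-3,6,8,8-tetramethyl-3a,4,8,8a-tetrahydroazulen-7(1H)-one, via lithium enolate 8 (not isolated), via monomethyl ketone 9 (not isolated), via lithium enolate 10 (not isolated)
Conditions: LiN(iPr)2, THF, −78 °C, then MeI; second charge of LiN(iPr)2, then MeI, −78 → 0 °C
Reagents that add atoms: iodomethane CI
Why: Two kinetic enolate methylations: the only enolisable α-position is the newly inserted methylene (the other α-carbon is vinylic), so both methyl groups should end up there and no stereocentre remains at that carbon.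

Step 5
Reactants: 11 gem-dimethyl dienone
Product: 12 cyclopentene epoxide of 11 with the oxygen on the face of the ring-fusion hydrogens
Conditions: mCPBA, NaHCO3, CH2Cl2, 0 °C
Reagents that add atoms: 3-chloroperoxybenzoic acid OOC(=O)c1cccc(Cl)c1
Why: Prilezhaev epoxidation: the electrophilic peracid should select the electron-rich trisubstituted cyclopentene over the enone and approach the convex face of the cis-fused bicycle, the face of the two ring-fusion hydrogens and away from the gem-dimethyl carbon, which places the oxygen where the tertiary hydroxyl is needed.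

Step 6
Reactants: 12 epoxy enone
Product: 13 epoxy diene (7-methylidene analogue of 12)
Conditions: Ph3PCH3Br, KOtBu, toluene, 90 °C
Reagents that add atoms: methyltriphenylphosphonium bromide C[P+](c1ccccc1)(c1ccccc1)c1ccccc1.[Br-]
Why: Wittig methylenation with the salt-free ylide at elevated temperature, a known answer to hindered ketones, converts the enone into the exocyclic diene, the ketone being unable to enolise towards the quaternary carbon and the trisubstituted epoxide being inert to the ylide.

Step 7
Reactants: 13 epoxy diene
Product: 14 cis-fused 3,6,8,8-tetramethyl-7-methylidene-1,2,3,3a,4,7,8,8a-octahydroazulen-3-ol (hydroxyl cis to the ring-fusion hydrogens)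
Conditions: LiEt3BH, THF, 0 °C → rt; aq. NH4Cl
Reagents that add atoms: none
Why: SN2 opening of the epoxide by hydride at its less substituted carbon leaves the oxygen on the methyl-bearing carbon, so the tertiary alcohol keeps the configuration set in step 5 and the diene is untouched.

Step 8
Reactants: 15 4,4-diethoxybutanenitrile
Product: 16 4-oxobutanenitrile
Conditions: 1 M HCl, THF–H2O, rt
Reagents that add atoms: water O
Why: Acid-catalysed acetal hydrolysis liberates the aldehyde while the nitrile is stable to dilute acid at room temperature.

Step 9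
Reactants: 17 nerol
Product: 18 neryl chloride
Conditions: PPh3, CCl4, reflux
Reagents that add atoms: carbon tetrachloride ClC(Cl)(Cl)Cl
Why: Appel chlorination of the primary allylic alcohol proceeds by SN2 displacement of the oxyphosphonium group and should keep the Z geometry.

Step 10
Reactants: 18 neryl chloride
Product: 19 neryl pinacol boronate
Conditions: B2pin2, Pd2(dba)3 (1 mol%), THF, 60 °C
Reagents that add atoms: bis(pinacolato)diboron CC1(C)OB(OC1(C)C)B1OC(C)(C)C(C)(C)O1
Why: Palladium-catalysed borylation of the allylic chloride with the diboron reagent gives the linear allylboronate, and the Z geometry should survive because syn–anti exchange of the allylpalladium intermediate would need a σ-bond at the fully substituted terminus.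

Step 11
Reactants: 19 neryl pinacol boronate; 16 4-oxobutanenitrile
Product: 21 (4R,5R)-5-ethenyl-4-hydroxy-5,9-dimethyldec-8-enenitrile, via O-boryl ether 20 (not isolated)
Conditions: (S)-TRIP [(S)-3,3′-bis(2,4,6-triisopropylphenyl)-1,1′-binaphthyl-2,2′-diyl hydrogen phosphate] (5 mol%), 4 Å molecular sieves, toluene, −30 °C; then aq. NaOH work-up
Reagents that add atoms: none
Why: Chiral phosphoric acid-catalysed allylboration through a closed six-membered chair: the Z boronate puts the homoprenyl group axial and the methyl equatorial, which fixes the relative configuration (hydroxyl and methyl syn when the two chains are drawn anti), and the (S)-acid is chosen to direct addition to the Si face of the aldehyde, the (R)-acid being expected to favour the Re face.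

Step 12
Reactants: 21 homoallylic alcohol
Product: 22 (4R,5R)-7-[(2S)-3,3-dimethyloxiran-2-yl]-5-ethenyl-4-hydroxy-5-methylheptanenitrile
Conditions: L-fructose-derived (ent-)Shi ketone (0.3 equiv), Oxone (2KHSO5·KHSO4·K2SO4), K2CO3, Bu4NHSO4, MeCN–CH2(OMe)2–aq. Na2B4O7 buffer, 0 °C
Reagents that add atoms: potassium peroxymonosulfate [K+].[O-]S(=O)(=O)OO
Why: Shi epoxidation: the chiral dioxirane attacks the electron-rich trisubstituted alkene and leaves the hindered vinyl group alone, and the L-fructose-derived catalyst should give the (S) epoxide by reagent control.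

Step 13
Reactants: 22 hydroxy epoxide
Product: 23 3-[(2R,3R,6S)-3-ethenyl-6-hydroxy-3,7,7-trimethyloxepan-2-yl]propanenitrile
Conditions: (+)-camphor-10-sulfonic acid (0.1 equiv), CH2Cl2, −20 → 0 °C
Reagents that add atoms: none
Why: Acid-catalysed intramolecular epoxide opening in the 7-endo-tet mode: the protonated trisubstituted epoxide carries most of its positive charge on the tertiary carbon, so the secondary hydroxyl should attack there and close the 2,2-dimethyloxepane, the secondary C–O bond and hence the (S) carbinol being untouched.

Step 14
Reactants: 23 vinyl oxepanol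
Product: 25 3-[(2R,3S,6S)-3-formyl-6-hydroxy-3,7,7-trimethyloxepan-2-yl]propanenitrile, via ozonide 24 (not isolated)
Conditions: O3, CH2Cl2, −78 °C; then PPh3, −78 °C → rt
Reagents that add atoms: ozone [O-][O+]=O
Why: Ozonolysis of the only alkene and reduction of the ozonide gives the α-quaternary aldehyde, which cannot epimerise and should not form a bridged lactol because the ring hydroxyl is trans to the formyl group.

Step 15
Reactants: 25 aldehyde
Product: 26 3-[(2R,3R,6S)-6-hydroxy-3-[(E)-2-iodoethenyl]-3,7,7-trimethyloxepan-2-yl]propanenitrile
Conditions: CrCl2 (6 equiv), CHI3 (2 equiv), THF–1,4-dioxane, 0 °C → rt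
Reagents that add atoms: iodoform IC(I)I
Why: Takai olefination: the gem-dichromium species from iodoform adds to the aldehyde and eliminates to the E-vinyl iodide, tolerating the free hydroxyl and the nitrile.

Step 16
Reactants: 14 diene alcohol; 26 vinyl iodide
Product: 28 coupled (E)-alkene nitrile, via alkylborane 27 (not isolated)
Conditions: 9-BBN (2.2 equiv), THF, 0 °C → rt; then 26, Pd(dppf)Cl2 (5 mol%), AsPh3, Cs2CO3, DMF–H2O, rt
Reagents that add atoms: none
Why: Hydroboration then B-alkyl Suzuki–Miyaura coupling: 9-BBN adds only to the exocyclic methylene of the diene, boron to the terminal carbon and hydrogen to the ring carbon from the convex face (that of the ring-fusion hydrogens, anti to the axial methyl of the neighbouring gem-dimethyl carbon), which sets the ring-C stereocentre with the CH2 branch equatorial and cis to the nearer ring-D bond, and the alkylborane couples with the vinyl iodide with retention of the E geometry.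

Step 17
Reactants: 28 nitrile
Product: 30 alkenal (ring-B seco aldehyde), via aluminium aldimine 29 (not isolated)
Conditions: iBu2AlH (4 equiv), CH2Cl2, −78 °C; then aq. KNaC4H4O6, rt
Reagents that add atoms: water O
Why: Partial reduction of the nitrile by the aluminium hydride stops at the N-aluminio aldimine at −78 °C, which is hydrolysed to the aldehyde on work-up, the three hydroxyl groups merely consuming hydride.

Step 18
Reactants: 30 alkenal
Product: 31 ring-B ketone (tetracyclic cyclohexanone lacking the carbinol methyl)
Conditions: tert-dodecanethiol (0.3 equiv), AIBN (0.2 equiv, in portions), chlorobenzene (0.01 M), 80 °C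
Reagents that add atoms: none
Why: The thiyl radical from the thiol abstracts the aldehydic hydrogen (polarity-reversal catalysis), the nucleophilic acyl radical adds to the alkene carbon next to the quaternary centre, and the secondary alkyl radical so formed takes hydrogen back from the thiol, which carries the chain. The closest known reaction type is the thiol-catalysed intramolecular hydroacylation of alkenals (acyl-radical cyclization), here applied to a new substrate. Ring B closes in the 6-exo-trig mode through a chair in which the two oxepane bonds on the quaternary carbon and on the O–CH stay equatorial and the angular methyl is axial. The one new stereocentre, the bridge-bearing CH, is set by the alkene branch taking the pseudo-equatorial position in that chair, and since it lies next to the new ketone any minor epimer can be equilibrated to the same, more stable equatorial isomer. The step needs exo over 7-endo regioselectivity, which the alkyl substituent on the distal alkene carbon and the geometry of the trans-substituted oxepane should secure, and it needs the acyl radical to spare the ring-C alkene, which is out of reach of any favourable ring size. Decarbonylation is slow for a primary acyl radical at 80 °C, and the bulky thiol is kept catalytic so that hydrogen abstraction from the hindered allylic CH of ring C should not compete.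

Step 19
Reactants: 31 ring-B ketone
Product: 32 triol (the target with ring A as its (S)-secondary alcohol)
Conditions: MeLi (5 equiv), CeCl3 (5 equiv), THF, −78 °C; aq. NH4Cl
Reagents that add atoms: methyllithium [Li]C
Why: 1,2-Addition of the organocerium reagent with little enolisation: axial approach to the ring-B ketone is blocked by the syn-axial angular methyl on the quaternary carbon two atoms away, so methyl should enter equatorially and the new hydroxyl become axial, cis to that methyl and to the equatorial bridge, as in the target.

Step 20
Reactants: 32 triol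
Product: 33 target
Conditions: Dess–Martin periodinane, NaHCO3, CH2Cl2, 0 °C → rt
Reagents that add atoms: none
Why: Dess–Martin oxidation converts the only secondary alcohol into the ring-A ketone while the two tertiary alcohols and the trisubstituted alkene cannot react.

**Compound list**
1 | (R)-(−)-carvone | CC1=CC[C@@H](C(C)=C)CC1=O | starting material
2 | lithium 6-methyl-3-(prop-1-en-2-yl)cyclohexa-1,5-dien-1-olate (α′-dienolate of 1) | CC1=CC[C@@H](C(C)=C)C=C1O[Li] | intermediate
3 | (5R,6S)-2-methyl-5-(prop-1-en-2-yl)-6-(prop-2-en-1-yl)cyclohex-2-en-1-one (trans-6-allylcarvone) | CC1=CC[C@@H](C(C)=C)[C@H](CC=C)C1=O | intermediate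
4 | (3aR,7aS)-3,6-dimethyl-1,3a,4,7a-tetrahydro-7H-inden-7-one (trans-fused) | CC1=CC[C@@H]2[C@H](CC=C2C)C1=O | intermediate
5 | (3aR,7aR)-3,6-dimethyl-1,3a,4,7a-tetrahydro-7H-inden-7-one (cis-fused) | CC1=CC[C@@H]2[C@@H](CC=C2C)C1=O | intermediate
6 | cis-fused 3,6-dimethyl-8-(trimethylsilyl)-3a,4,8,8a-tetrahydroazulen-7(1H)-one (either configuration at the silyl-bearing carbon) | CC1=CC[C@@H]2[C@@H](CC=C2C)C([Si](C)(C)C)C1=O | intermediate
7 | (3aR,8aS)-3,6-dimethyl-3a,4,8,8a-tetrahydroazulen-7(1H)-one (cis-fused) | CC1=CC[C@@H]2[C@@H](CC=C2C)CC1=O | intermediate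
8 | lithium enolate of 7 (enolised towards the inserted CH2) | CC1=CC[C@@H]2[C@@H](CC=C2C)C=C1O[Li] | intermediate
9 | cis-fused 3,6,8-trimethyl-3a,4,8,8a-tetrahydroazulen-7(1H)-one (either configuration at C-8) | CC1=CC[C@@H]2[C@@H](CC=C2C)C(C)C1=O | intermediate
10 | lithium enolate of 9 | CC1=CC[C@@H]2[C@@H](CC=C2C)C(C)=C1O[Li] | intermediate
11 | (3aR,8aR)-3,6,8,8-tetramethyl-3a,4,8,8a-tetrahydroazulen-7(1H)-one (cis-fused) | CC1=CC[C@@H]2[C@@H](CC=C2C)C(C)(C)C1=O | intermediate
12 | 2,3-epoxide of 11, oxygen cis to the ring-fusion hydrogens | CC1=CC[C@@H]2[C@@H](C[C@H]3O[C@@]23C)C(C)(C)C1=O | intermediate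
13 | 7-methylidene analogue of 12 (epoxy diene) | CC1=CC[C@@H]2[C@@H](C[C@H]3O[C@@]23C)C(C)(C)C1=C | intermediate
14 | cis-fused 3,6,8,8-tetramethyl-7-methylidene-1,2,3,3a,4,7,8,8a-octahydroazulen-3-ol, hydroxyl cis to the ring-fusion hydrogens | CC1=CC[C@@H]2[C@@H](CC[C@@]2(C)O)C(C)(C)C1=C | intermediate
15 | 4,4-diethoxybutanenitrile | CCOC(CCC#N)OCC | starting material
16 | 4-oxobutanenitrile | O=CCCC#N | intermediate
17 | nerol, (2Z)-3,7-dimethylocta-2,6-dien-1-ol | CC(C)=CCC/C(C)=C\CO | starting material
18 | neryl chloride, (2Z)-1-chloro-3,7-dimethylocta-2,6-diene | CC(C)=CCC/C(C)=C\CCl | intermediate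
19 | 2-[(2Z)-3,7-dimethylocta-2,6-dien-1-yl]-4,4,5,5-tetramethyl-1,3,2-dioxaborolane | CC(C)=CCC/C(C)=C\CB1OC(C)(C)C(C)(C)O1 | intermediate
20 | O-(pinacolatoboryl) ether of 21 | N#CCC[C@@H](OB1OC(C)(C)C(C)(C)O1)[C@@](C)(C=C)CCC=C(C)C | intermediate
21 | (4R,5R)-5-ethenyl-4-hydroxy-5,9-dimethyldec-8-enenitrile | N#CCC[C@@H](O)[C@@](C)(C=C)CCC=C(C)C | intermediate
22 | (4R,5R)-7-[(2S)-3,3-dimethyloxiran-2-yl]-5-ethenyl-4-hydroxy-5-methylheptanenitrile | N#CCC[C@@H](O)[C@@](C)(C=C)CC[C@@H]1OC1(C)C | intermediate
23 | 3-[(2R,3R,6S)-3-ethenyl-6-hydroxy-3,7,7-trimethyloxepan-2-yl]propanenitrile | C=C[C@@]1(C)CC[C@H](O)C(C)(C)O[C@@H]1CCC#N | intermediate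
24 | 1,2,4-trioxolane (ozonide) of 23 | O1COC(O1)[C@@]2(C)CC[C@H](O)C(C)(C)O[C@@H]2CCC#N | intermediate
25 | 3-[(2R,3S,6S)-3-formyl-6-hydroxy-3,7,7-trimethyloxepan-2-yl]propanenitrile | O=C[C@@]1(C)CC[C@H](O)C(C)(C)O[C@@H]1CCC#N | intermediate
26 | 3-[(2R,3R,6S)-6-hydroxy-3-[(E)-2-iodoethenyl]-3,7,7-trimethyloxepan-2-yl]propanenitrile | I/C=C/[C@@]1(C)CC[C@H](O)C(C)(C)O[C@@H]1CCC#N | intermediate
27 | B-alkyl-9-BBN from 14 (boron on the new CH2, ring CH with hydrogen cis to the ring-fusion hydrogens) | CC1=CC[C@@H]2[C@@H](CC[C@@]2(C)O)C(C)(C)[C@H]1CB1C2CCCC1CCC2 | intermediate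
28 | coupled nitrile: rings C/D joined through CH2–CH=CH (E) to the quaternary carbon of the oxepane 26 | CC1=CC[C@@H]2[C@@H](CC[C@@]2(C)O)C(C)(C)[C@H]1C/C=C/[C@@]1(C)CC[C@H](O)C(C)(C)O[C@@H]1CCC#N | intermediate
29 | N-(diisobutylaluminio)aldimine of 28 (hydroxyl groups drawn free) | CC1=CC[C@@H]2[C@@H](CC[C@@]2(C)O)C(C)(C)[C@H]1C/C=C/[C@@]1(C)CC[C@H](O)C(C)(C)O[C@@H]1CCC=N[Al](CC(C)C)CC(C)C | intermediate
30 | aldehyde corresponding to nitrile 28 | CC1=CC[C@@H]2[C@@H](CC[C@@]2(C)O)C(C)(C)[C@H]1C/C=C/[C@@]1(C)CC[C@H](O)C(C)(C)O[C@@H]1CCC=O | intermediate
31 | tetracyclic ring-B ketone: trans-fused oxepane–cyclohexanone, bridge equatorial, ring A as (S)-alcohol | CC1=CC[C@@H]2[C@@H](CC[C@@]2(C)O)C(C)(C)[C@H]1CC[C@@H]1[C@@]2(C)CC[C@H](O)C(C)(C)O[C@@H]2CCC1=O | intermediate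
32 | triol: the target with the ring-A ketone as (S)-secondary alcohol | CC1=CC[C@@H]2[C@@H](CC[C@@]2(C)O)C(C)(C)[C@H]1CC[C@@H]1[C@@]2(C)CC[C@H](O)C(C)(C)O[C@@H]2CC[C@]1(C)O | intermediate
33 | target | CC1=CC[C@@H]2[C@@H](CC[C@@]2(C)O)C(C)(C)[C@H]1CC[C@@H]1[C@@]2(C)CCC(=O)C(C)(C)O[C@@H]2CC[C@]1(C)O | target

**Count and risks**
Total steps: 20. Longest linear sequence: 12 steps (steps 1–7 then 16–20 from (R)-carvone; equally steps 9–15 then 16–20 from nerol).

Step 18 (key step). The thiyl radical may abstract the allylic hydrogen of ring C reversibly, which would scramble that centre or move the ring-C double bond; the chain may also be too short, so that the acyl radical is only returned to aldehyde. The fallback sets out from 30 and avoids thiyl radicals. Pinnick oxidation (NaClO2, NaH2PO4, 2-methylbut-2-ene, tBuOH–H2O) should give the carboxylic acid F1. (PhSe)2 and PBu3 should convert it into the Se-phenyl selenoester F2. Bu3SnH with AIBN in benzene at 80 °C under high dilution should generate the same acyl radical by selenium abstraction in a stannane chain. The fallback comes back to the route at 31.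

Step 13. The hydroxyl may attack the secondary epoxide carbon in the 6-exo mode and give a tetrahydropyran, or the opened epoxide may suffer a hydride shift. The fallback sets out from 21 and forms the ring oxygen–carbon bond on the alkene instead. Hg(OCOCF3)2 in MeNO2 at 0 °C should add to the more nucleophilic trisubstituted alkene and the hydroxyl should attack the tertiary carbon (Markovnikov alkoxymercuration), giving the organomercurial oxepane F3. Oxidative demercuration (NaBH4, O2, DMF) should give 23 together with its ring-carbinol epimer F4, which is separated. The fallback comes back at 23.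

Step 3. A second insertion into the product ketone, oxirane formation, or cycloaddition of the diazo compound to the enone may erode the homologation. The fallback sets out from 5. Ethyl diazoacetate with BF3·OEt2 should give the ring-expanded β-keto ester F5, which as an enolisable β-dicarbonyl does not insert again. K2CO3 and MeI should methylate it to F6. Krapcho dealkoxycarbonylation (LiCl, wet DMSO, 150 °C) should give the monomethyl ketone 9, where the fallback comes back; 9 then takes one LiN(iPr)2/MeI cycle to 11 as in step 4.

Further compounds
F1 | step 18 | carboxylic acid corresponding to aldehyde 30 | CC1=CC[C@@H]2[C@@H](CC[C@@]2(C)O)C(C)(C)[C@H]1C/C=C/[C@@]1(C)CC[C@H](O)C(C)(C)O[C@@H]1CCC(=O)O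
F2 | step 18 | Se-phenyl selenoester of F1 | CC1=CC[C@@H]2[C@@H](CC[C@@]2(C)O)C(C)(C)[C@H]1C/C=C/[C@@]1(C)CC[C@H](O)C(C)(C)O[C@@H]1CCC(=O)[Se]c1ccccc1
F3 | step 13 | 3-[(2R,3R)-3-ethenyl-3,7,7-trimethyl-6-(trifluoroacetoxymercurio)oxepan-2-yl]propanenitrile (either configuration at the mercury-bearing carbon) | C=C[C@@]1(C)CCC([Hg]OC(=O)C(F)(F)F)C(C)(C)O[C@@H]1CCC#N
F4 | step 13 | 3-[(2R,3R,6R)-3-ethenyl-6-hydroxy-3,7,7-trimethyloxepan-2-yl]propanenitrile (ring-carbinol epimer of 23) | C=C[C@@]1(C)CC[C@@H](O)C(C)(C)O[C@@H]1CCC#N
F5 | step 3 | ethyl cis-fused 3,6-dimethyl-7-oxo-1,3a,4,7,8,8a-hexahydroazulene-8-carboxylate | CC1=CC[C@@H]2[C@@H](CC=C2C)C(C(=O)OCC)C1=O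
F6 | step 3 | ethyl cis-fused 3,6,8-trimethyl-7-oxo-1,3a,4,7,8,8a-hexahydroazulene-8-carboxylate | CC1=CC[C@@H]2[C@@H](CC=C2C)C(C)(C(=O)OCC)C1=O
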